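The isoflavone is cut at C3–C1′ and O1–C2. Both carbons of the first bond are innately nucleophilic: C3 is the α-carbon of a ring A 2-hydroxyaryl enaminone and C1′ is the para carbon of ring B, a 2,6-dimethoxyphenol whose ortho sites carry the methoxy groups. One anodic operation, free of halogen and metal, should join them and let the ring A hydroxyl displace dimethylamine to close ring C. The precursor is the dimethylamino enaminone of a 6′-hydroxy-2′-methoxy-3′-methylacetophenone whose 4′-oxygen is masked as a pivalate, which withstands the acidic oxidative C–H hydroxylation used to install the 6′-hydroxyl and keeps ring A hard to oxidise.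

Key step: step 5

Remark: the open-chain coupling product 9 is written as its neutral E enaminone; in HFIP it is expected to react on through its iminium tautomer.

Step 1
Reactants: 1 2',4'-dihydroxy-3'-methylacetophenone
Product: 2 (4-acetyl-3-hydroxy-2-methylphenyl) 2,2-dimethylpropanoate
Conditions: PivCl (1.05 equiv), Et3N, CH2Cl2, 0 °C to rt
Reagents that add atoms: pivaloyl chloride, CC(C)(C)C(=O)Cl
Why: Chemoselective O-acylation of a phenol: the 2'-hydroxyl is hydrogen-bonded to the acetyl carbonyl and flanked by methyl and acetyl, so the acid chloride should esterify only the free 4'-hydroxyl.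

Step 2
Reactants: 2 (4-acetyl-3-hydroxy-2-methylphenyl) 2,2-dimethylpropanoate
Product: 3 (4-acetyl-3-methoxy-2-methylphenyl) 2,2-dimethylpropanoate
Conditions: MeI, K2CO3, DMF, 40 °C
Reagents that add atoms: iodomethane, CI
Why: Williamson O-methylation of the chelated phenol in a dipolar aprotic solvent, in which dry carbonate should leave the hindered aryl pivalate untouched.

Step 3
Reactants: 3 (4-acetyl-3-methoxy-2-methylphenyl) 2,2-dimethylpropanoate
Product: 5 (4-acetyl-5-hydroxy-3-methoxy-2-methylphenyl) 2,2-dimethylpropanoate, via aryl trifluoroacetate 4 (not isolated)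
Conditions: [RuCl2(p-cymene)]2 (2.5 mol %), PhI(OCOCF3)2 (1.5 equiv), TFA/TFAA, 80 °C; then aq. NaHCO3, rt
Reagents that add atoms: [bis(trifluoroacetoxy)iodo]benzene, O=C(OI(OC(=O)C(F)(F)F)c1ccccc1)C(F)(F)F
Why: Ketone-directed ruthenium-catalysed ortho C–H oxygenation: the acetyl oxygen steers carboxylate-assisted cyclometalation at divalent ruthenium to C6'–H, the only ortho C–H left, the trivalent iodine reagent oxidises the ruthenacycle and C–O reductive elimination gives trifluoroacetate 4, which the bicarbonate work-up hydrolyses, while the pivalate and the methyl ether tolerate hot TFA (a benzyl ether would not) and the ester-deactivated ring resists the oxidant.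

Step 4
Reactants: 5 (4-acetyl-5-hydroxy-3-methoxy-2-methylphenyl) 2,2-dimethylpropanoate; 6 N,N-dimethylformamide dimethyl acetal
Product: 7 {4-[(2E)-3-(dimethylamino)prop-2-enoyl]-5-hydroxy-3-methoxy-2-methylphenyl} 2,2-dimethylpropanoate
Conditions: toluene, 90 °C
Reagents that add atoms: none
Why: Enaminone formation by condensation of the methyl ketone with the amide acetal (two methanol lost), which should give the thermodynamically preferred E vinylogous amide and leave the chelated 6'-hydroxyl unmethylated.

Step 5
Reactants: 7 {4-[(2E)-3-(dimethylamino)prop-2-enoyl]-5-hydroxy-3-methoxy-2-methylphenyl} 2,2-dimethylpropanoate; 8 2,6-dimethoxyphenol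
Product: 10 [3-(4-hydroxy-3,5-dimethoxyphenyl)-5-methoxy-6-methyl-4-oxo-4H-chromen-7-yl] 2,2-dimethylpropanoate, via α-aryl enaminone 9 (not isolated)
Conditions: undivided cell, graphite anode, Pt cathode, Bu4NBF4 (0.1 M), HFIP, constant current, 8 (1.5 equiv) added slowly, ca. 2.2 F per mol of 8, rt; then 40 °C
Reagents that add atoms: none
Why: Proposed new method: phenol 8, the most easily oxidised species in the cell (two ortho methoxy donors; HFIP hydrogen-bonds to the vinylogous amide of 7 and raises its potential), should lose two electrons and a proton at the anode to give a phenoxonium-type electrophile, which the nucleophilic α-carbon of enaminone 7 attacks at the para carbon; loss of the para proton rearomatises ring B and gives 9 with the C3–C1′ bond in place, while the protons are reduced to H2 at the cathode. In the weakly acidic medium 9 is in equilibrium with its C3-protonated iminium form, and the ring A hydroxyl adds to the iminium carbon (6-exo-trig with respect to C=N) before dimethylamine is expelled, which forms the O1–C2 bond and aromatises ring C. The closest known reaction types are the anodic dehydrogenative phenol–arene cross-coupling in HFIP and the oxidative α-C–H functionalisation with annulation of 2-hydroxyaryl enaminones to 3-substituted chromones. No stereocenter is formed. The step needs cross-coupling over phenol homo-coupling and attack at the para carbon only: slow addition keeps 8 scarce beside the better nucleophile 7, the pivalate-deactivated ring A should oxidise later than 8, and the two methoxy groups of 8 leave only its para position free. The charge is limited to little more than two faradays per mole of phenol consumed because the phenolic product 10 can itself be oxidised.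

Step 6
Reactants: 10 [3-(4-hydroxy-3,5-dimethoxyphenyl)-5-methoxy-6-methyl-4-oxo-4H-chromen-7-yl] 2,2-dimethylpropanoate
Product: 11 7-hydroxy-3-(4-hydroxy-3,5-dimethoxyphenyl)-5-methoxy-6-methyl-4H-chromen-4-one
Conditions: K2CO3, MeOH, rt; then aq. NH4Cl
Reagents that add atoms: none
Why: Base-catalysed transesterification (methanolysis) of the aryl pivalate, which should be easy because the 7-oxychromone is a good leaving group, while the three methyl ethers are inert and the phenoxides formed shield the pyranone from methoxide at room temperature.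

Compound list
1 | 2',4'-dihydroxy-3'-methylacetophenone | CC(=O)c1ccc(O)c(C)c1O | starting material
2 | (4-acetyl-3-hydroxy-2-methylphenyl) 2,2-dimethylpropanoate | CC(=O)c1ccc(OC(=O)C(C)(C)C)c(C)c1O | intermediate
3 | (4-acetyl-3-methoxy-2-methylphenyl) 2,2-dimethylpropanoate | CC(=O)c1ccc(OC(=O)C(C)(C)C)c(C)c1OC | intermediate
4 | {4-acetyl-3-methoxy-2-methyl-5-[(trifluoroacetyl)oxy]phenyl} 2,2-dimethylpropanoate | CC(=O)c1c(OC(=O)C(F)(F)F)cc(OC(=O)C(C)(C)C)c(C)c1OC | intermediate
5 | (4-acetyl-5-hydroxy-3-methoxy-2-methylphenyl) 2,2-dimethylpropanoate | CC(=O)c1c(O)cc(OC(=O)C(C)(C)C)c(C)c1OC | intermediate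
6 | N,N-dimethylformamide dimethyl acetal | COC(OC)N(C)C | starting material
7 | {4-[(2E)-3-(dimethylamino)prop-2-enoyl]-5-hydroxy-3-methoxy-2-methylphenyl} 2,2-dimethylpropanoate | CN(C)/C=C/C(=O)c1c(O)cc(OC(=O)C(C)(C)C)c(C)c1OC | intermediate
8 | 2,6-dimethoxyphenol | COc1cccc(OC)c1O | starting material
9 | {4-[(2E)-3-(dimethylamino)-2-(4-hydroxy-3,5-dimethoxyphenyl)prop-2-enoyl]-5-hydroxy-3-methoxy-2-methylphenyl} 2,2-dimethylpropanoate | CN(C)/C=C(/C(=O)c1c(O)cc(OC(=O)C(C)(C)C)c(C)c1OC)c1cc(OC)c(O)c(OC)c1 | intermediate
10 | [3-(4-hydroxy-3,5-dimethoxyphenyl)-5-methoxy-6-methyl-4-oxo-4H-chromen-7-yl] 2,2-dimethylpropanoate | COc1cc(-c2coc3cc(OC(=O)C(C)(C)C)c(C)c(OC)c3c2=O)cc(OC)c1O | intermediate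
11 | 7-hydroxy-3-(4-hydroxy-3,5-dimethoxyphenyl)-5-methoxy-6-methyl-4H-chromen-4-one | COc1cc(-c2coc3cc(O)c(C)c(OC)c3c2=O)cc(OC)c1O | target

Total step count: 6. Longest linear sequence: 6 steps (from 1; compounds 6 and 8 are used as purchased).

Steps most likely to fail

Step 5 (proposed new method). The phenol-derived intermediate may couple with a second phenol faster than the enaminone traps it. The enaminone may also be oxidised itself or close early to the 3-unsubstituted chromone, and the phenolic product may be oxidised further. The fallback uses known chemistry, sets out from 7 and returns at 10. Iodine-induced cyclisation of 7 (I2, pyridine, CHCl3, rt) should give [3-iodo-5-methoxy-6-methyl-4-oxo-4H-chromen-7-yl] 2,2-dimethylpropanoate F1. Suzuki–Miyaura coupling of F1 with commercial 2,6-dimethoxy-4-(4,4,5,5-tetramethyl-1,3,2-dioxaborolan-2-yl)phenol (Pd(dppf)Cl2, CsF, 1,4-dioxane, 80 °C) should then give 10.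

Step 3. The trivalent iodine reagent may oxidise the acetyl α-carbon or the ring, cyclometalation of a ketone twisted by its two ortho neighbours may be sluggish, and some pivalate may be lost in hot acid. The fallback sets out from 3 and returns at 5. Ketone-directed iridium-catalysed ortho C–H borylation ([Ir(OMe)(cod)]2, AsPh3, B2pin2, octane, 120 °C) should give [4-acetyl-3-methoxy-2-methyl-5-(4,4,5,5-tetramethyl-1,3,2-dioxaborolan-2-yl)phenyl] 2,2-dimethylpropanoate F2. Oxidation of its C–B bond (KHSO5, acetone/H2O, 0 °C) should give 5.

Step 2. The pivaloyl group may be transferred or lost under the basic alkylation, which would let the freed 4'-oxygen be methylated, or the hindered hydrogen-bonded phenol may be methylated incompletely. The fallback sets out from 1 and returns at 3, using an ether as the temporary group and acylating last. 4'-O-Benzylation (BnBr, K2CO3, acetone, reflux) should give 1-[4-(benzyloxy)-2-hydroxy-3-methylphenyl]ethanone F3. Methylation (MeI, K2CO3, DMF, 60 °C) should give 1-[4-(benzyloxy)-2-methoxy-3-methylphenyl]ethanone F4. Hydrogenolysis (H2, 10% Pd/C, EtOAc, rt) should give 1-(4-hydroxy-2-methoxy-3-methylphenyl)ethanone F5, and acylation (PivCl, Et3N, CH2Cl2, 0 °C) should give 3.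

Further compounds
F1 | step 5 | [3-iodo-5-methoxy-6-methyl-4-oxo-4H-chromen-7-yl] 2,2-dimethylpropanoate | COc1c(C)c(OC(=O)C(C)(C)C)cc2occ(I)c(=O)c12
F2 | step 3 | [4-acetyl-3-methoxy-2-methyl-5-(4,4,5,5-tetramethyl-1,3,2-dioxaborolan-2-yl)phenyl] 2,2-dimethylpropanoate | CC(=O)c1c(B2OC(C)(C)C(C)(C)O2)cc(OC(=O)C(C)(C)C)c(C)c1OC
F3 | step 2 | 1-[4-(benzyloxy)-2-hydroxy-3-methylphenyl]ethanone | CC(=O)c1ccc(OCc2ccccc2)c(C)c1O
F4 | step 2 | 1-[4-(benzyloxy)-2-methoxy-3-methylphenyl]ethanone | CC(=O)c1ccc(OCc2ccccc2)c(C)c1OC
F5 | step 2 | 1-(4-hydroxy-2-methoxy-3-methylphenyl)ethanone | CC(=O)c1ccc(O)c(C)c1OC
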